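## The problem

Target 18 is an isoflavone: a 7-hydroxychromen-4-one (rings A and C, unprimed positions) that carries at C3 a benzene ring B, which is fused across C4a'–C8a' to a 2,2-dimethyl-2H-pyran (ring D, primed chromene positions). Ring B is pentasubstituted. Going round from C5' it bears the chromone, the pyran carbon C4', the ring oxygen, a free hydroxyl at C8' and a methyl ether at C7', so three neighbouring oxygens must be told apart and the C3–C5' bond is flanked by the pyran. The target has no stereocentre; the only one met on the way, C3 of an isoflavanone, is erased again, so the difficulty is regiochemical and chemoselective, not stereochemical. Three groups do not survive rough treatment: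

- the chromene, which acid protonates at C3' to a C4' cation stabilised by the C7' methoxy group para to C4a';
- the pyranone ring C, which hydroxide opens at C2;
- the C8' phenol next to a methoxy group, which quinone oxidants attack.

The phenols must therefore stay masked until the last oxidation is over and then be freed without hydrogenation, strong base or a hard Lewis acid. The enabling feature is that ring C is a benzofuran-3(2H)-one enlarged by one carbon: C3, which bears ring B, lies between the carbonyl carbon C4 and the oxygen-bound methylene C2. If an aryl-substituted carbon can be inserted into that bond of a coumaranone, ring C and the C3–C5' link arise together, and the inserted carbon can be the formyl carbon of a ring B aldehyde.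

## Retrosynthesis

**18 from 17.** The two phenolic O–H bonds are traced back to an acetate on O7 and a methoxymethyl (MOM) ether on O8'. The acetate is chosen because it is electron-withdrawing, which the ring expansion needs. The MOM ether is chosen because it survives base, heat, hydrogenation and quinone oxidation. Both should fall in one treatment with acidic methanol; benzyl ethers would call for hydrogenolysis, which the chromene forbids, or a boron halide.

**17 from 15.** Four hydrogens are added back, across C2–C3 and C3'–C4'. This is preferred to carrying the chromene through, because a diazo carbon ortho to an alkenyl group cyclises onto it, and because an isoflavanone is what a ketone homologation delivers. The forward step asks one quinone oxidant to dehydrogenate a benzylic chroman position activated by a para methoxy group and an α-aryl ketone, with both phenols masked. Compound 16, with ring D already unsaturated, is the expected intermediate.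

**15 from 11 and 9.** The C3–C4 and C2–C3 bonds are cut, which removes C3 with ring B from ring C and leaves coumaranone 11 and aryldiazomethane 13. Compound 13 is released from tosylhydrazone 9 through its salt 12 and adds to 11 to give betaine 14. The neighbouring cuts are weaker for this target:

- cutting C3–C5' needs a ring B organometallic or halide and a coupling next to the pyran;
- cutting at C2 needs a homologated arylacetic acid.

The chosen cut uses the formyl carbon of a ring B aldehyde directly and halves the molecule. It asks the forward reaction to shift the O-bound CH2 and not the ring A carbon. Electron-rich aryl groups migrate well in such homologations, so ring A is made electron-poor with the acetate, and a fallback through a conventional ring C synthesis from the same 9 is kept ready.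

**9 from 7 and 8.** The C=N bond is cut to chroman aldehyde 7 and sulfonyl hydrazide 8, a plain condensation.

**7 from 6.** Two hydrogens are removed to give chromene aldehyde 6. The saturation is asked to spare the formyl group.

**6 from 4.** The C4a'–C4' bond is cut, which opens ring D to aryl propargyl ether 4. The thermal Claisen cascade, through allenylphenol 5, can only go to the one free ortho carbon because the other bears the MOM ether, so the ring fusion is fixed by the substitution pattern.

**4 from 2 and 3; 2 from 1.** The propargyl O–C bond is cut to phenol 2 and chloride 3. Phenol 2 comes from 1 by alkylating the more acidic hydroxyl para to the formyl group. All five ring B substituents are thus already in place in 1.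

**11 from 10.** The acetate is cut to give 10.

## Roads not taken

**Alternative 1:** The C3'=C4' bond of ring D is cut to a diene, the vinyl and 1,1-dimethylallyl ether compound A2. The second-generation Grubbs catalyst RuCl2(=CHPh)(H2IMes)(PCy3) would close ring D to bis-MOM isoflavone A1 with release of a two-carbon alkene.

- Merits: the closure is a known, neutral reaction to a six-membered cis alkene, the chromene appears late, and ring D never has to be reduced and re-oxidised.
- Weak points: A2 needs a ring B with a vinyl group ortho to the C3–C5' bond and a tertiary allyl aryl ether. Such ethers ionise and rearrange easily and are usually made by semihydrogenation of a propargyl ether of the type of 4, which closes to the chromene on heating without ruthenium. The C3–C5' bond would also have to be made by a coupling flanked on both sides.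
- Comparison: in certainty of the key step this road is better. The chosen plan sets against it nine operations in all, a ring D that comes from one thermal step, and no hindered coupling.

**Alternative 2:** Both carbon arms of ring B (C5'–CH2 and C4a'–C4') are cut back to an aryne from silyl triflate A4 and β-keto ester A5. CsF would free the aryne, which inserts into the acyl–CH2 bond to give arylacetate A3.

- Merits: two adjacent C–C bonds form in one mild step of a known class, with regiochemistry set by the methoxy group beside the aryne.
- Weak points: A4 takes several steps. The enone of A5 is open to conjugate addition. After A3 one of two methyl ethers must be cleaved, the pyranone closed, reduced and dehydrated, and all of rings A and C still built from the acetate arm.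
- Comparison: the precedent is better than for the ring expansion, but the route is roughly twice as long and builds substituents that 1 supplies ready-made. The chosen plan carries the unproven migration selectivity in exchange.

**Alternative 3:** Ring B itself is cut across C4a'–C8a' to cyclobutenone A7. Heating would open it to a dienylketene that closes by 6π electrocyclisation to prenylphenol A6.

- Merits: the substitution pattern of the arene is fully controlled, and the prenyl group lands ortho to the new hydroxyl.
- Weak points: A7 must carry a chromone, which does not tolerate the organometallic additions to squaric esters normally used to make such cyclobutenones. After A6 the middle methyl ether must be cleaved selectively and the prenylphenol cyclised oxidatively.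
- Comparison: the benzannulation is a known reaction class, which is an advantage over the chosen key step. Its regiochemical control, however, solves a problem that 1 already solves, and the chosen plan is much shorter.

Key step: step 7

Assumption: 15 and 16 are racemates and 14 is a mixture of diastereomers; this has no consequence because C3 becomes trigonal in step 8.

## Route

Step 1
Reactants: 1 3,4-dihydroxy-5-methoxybenzaldehyde (5-hydroxyvanillin)
Product: 2 3-hydroxy-5-methoxy-4-(methoxymethoxy)benzaldehyde
Conditions: MOMCl (1.05 equiv), K2CO3 (1.0 equiv), acetone, 0 °C → rt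
Reagents that add atoms: chloromethyl methyl ether, COCCl
Why: Williamson-type O-alkylation; the hydroxyl para to the formyl group is the more acidic, so one equivalent of base forms its phenoxide, which should be alkylated selectively, as is usual for 3,4-dihydroxybenzaldehydes.

Step 2
Reactants: 2 3-hydroxy-5-methoxy-4-(methoxymethoxy)benzaldehyde; 3 3-chloro-3-methylbut-1-yne
Product: 4 3-methoxy-4-(methoxymethoxy)-5-[(2-methylbut-3-yn-2-yl)oxy]benzaldehyde
Conditions: K2CO3 (2 equiv), KI (cat.), CuI (5 mol%), DMF, 60 °C
Reagents that add atoms: none
Why: Copper-assisted O-alkylation of a phenoxide with a tertiary propargylic chloride, the standard entry to aryl 1,1-dimethylpropargyl ethers; only one free hydroxyl is present.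

Step 3
Reactants: 4 3-methoxy-4-(methoxymethoxy)-5-[(2-methylbut-3-yn-2-yl)oxy]benzaldehyde
Product: 6 7-methoxy-8-(methoxymethoxy)-2,2-dimethyl-2H-chromene-5-carbaldehyde, via allenylphenol 5 (not isolated)
Conditions: PhNEt2, 190 °C, Ar
Reagents that add atoms: none
Why: Aromatic propargyl Claisen rearrangement; the [3,3] shift can only go to the unsubstituted ortho carbon between the ether oxygen and the formyl-bearing carbon, and enolisation to 5, a 1,5-hydrogen shift and oxa-6π electrocyclisation should then close the 2,2-dimethylchromene.

Step 4
Reactants: 6 7-methoxy-8-(methoxymethoxy)-2,2-dimethyl-2H-chromene-5-carbaldehyde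
Product: 7 7-methoxy-8-(methoxymethoxy)-2,2-dimethyl-3,4-dihydro-2H-chromene-5-carbaldehyde
Conditions: H2 (1 atm), 10% Pd/C, Ph2S (1 mol%), EtOAc, rt
Reagents that add atoms: none
Why: Catalytic hydrogenation on a sulfide-moderated Pd/C catalyst should saturate the cis-disubstituted styrenic C3–C4 bond while leaving the aromatic aldehyde and the benzylic C–O bonds untouched; no stereocentre arises.

Step 5
Reactants: 7 7-methoxy-8-(methoxymethoxy)-2,2-dimethyl-3,4-dihydro-2H-chromene-5-carbaldehyde; 8 4-methylbenzenesulfonohydrazide
Product: 9 N'-[(E)-[7-methoxy-8-(methoxymethoxy)-2,2-dimethyl-3,4-dihydro-2H-chromen-5-yl]methylidene]-4-methylbenzenesulfonohydrazide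
Conditions: MeOH, 50 °C, then 0 °C (crystallisation)
Reagents that add atoms: none
Why: Condensation of an aromatic aldehyde with a sulfonyl hydrazide should give the (E)-tosylhydrazone; no acid is added, so the MOM ether is not at risk.

Step 6
Reactants: 10 6-hydroxybenzofuran-3(2H)-one
Product: 11 3-oxo-2,3-dihydro-1-benzofuran-6-yl acetate
Conditions: Ac2O (1.05 equiv), pyridine (1.2 equiv), THF, 0 °C
Reagents that add atoms: acetic anhydride, CC(=O)OC(C)=O
Why: Selective O-acylation of the phenol with one equivalent of anhydride in the cold; the ketone is present as the keto tautomer, and the acetyl group is chosen to lower the electron density of ring A for step 7.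

Step 7
Reactants: 9 N'-[(E)-[7-methoxy-8-(methoxymethoxy)-2,2-dimethyl-3,4-dihydro-2H-chromen-5-yl]methylidene]-4-methylbenzenesulfonohydrazide; 11 3-oxo-2,3-dihydro-1-benzofuran-6-yl acetate
Product: 15 racemic 3-[7-methoxy-8-(methoxymethoxy)-2,2-dimethyl-3,4-dihydro-2H-chromen-5-yl]-4-oxo-3,4-dihydro-2H-chromen-7-yl acetate, via tosylhydrazone sodium salt 12 (not isolated), via aryldiazomethane 13 (not isolated), via diazonium alkoxide 14 (not isolated)
Conditions: 9 (1.5 equiv), NaOMe (1.0 equiv per 9), MeOH, rt, evaporation; BnEt3NCl (10 mol%), PhMe, 40 °C, filtration under Ar; filtrate added to 11, Sc(OTf)3 (10 mol%), PhMe, −78 → −20 °C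
Reagents that add atoms: none
Why: Proposed new method: NaOMe turns 9 into salt 12, which loses sodium 4-methylbenzenesulfinate at 40 °C under phase-transfer conditions (Bamford–Stevens cleavage) to give aryldiazomethane 13, used cold as a filtered, base-free solution. Its nucleophilic carbon should add to the Sc(OTf)3-bound ketone of 11, forming C3–C4 (isoflavone numbering) and giving diazonium alkoxide 14, after which the O-bound CH2 shifts to the diazonium carbon anti to the leaving N2 and forms C2–C3. The closest known reaction type is the Lewis-acid-catalysed Tiffeneau–Demjanov-type homologation of cycloalkanones with aryldiazomethanes, which has not been shown on benzofuran-3(2H)-ones. Ring C is not closed by a cyclisation but arises by enlargement of the existing furanone through this 1,2-shift, driven by loss of N2 and relief of five-ring strain, so no Baldwin mode applies. The new stereocentre C3 forms without control as the racemate, which is harmless because step 8 makes it trigonal. The step needs migration of C2 and not of the ring A carbon C3a (benzofuranone numbering); the acetyl group on O6 withdraws the oxygen lone pair para to C3a and so lowers the aryl migratory aptitude, the in-plane lone pair of O1 lies anti to the C2–C3 bond and supports its shift, and migration of C2 keeps the carbonyl conjugated with ring A. It also needs carbonyl addition to outrun O-alkylation of the enol tautomer and self-condensation of 11, for which the oxophilic Lewis acid, the absence of base and the low temperature are chosen.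

Step 8
Reactants: 15 racemic 3-[7-methoxy-8-(methoxymethoxy)-2,2-dimethyl-3,4-dihydro-2H-chromen-5-yl]-4-oxo-3,4-dihydro-2H-chromen-7-yl acetate
Product: 17 3-[7-methoxy-8-(methoxymethoxy)-2,2-dimethyl-2H-chromen-5-yl]-4-oxo-4H-chromen-7-yl acetate, via chromene isoflavanone 16 (not isolated)
Conditions: DDQ (3 equiv), 1,4-dioxane, 100 °C
Reagents that add atoms: none
Why: Quinone dehydrogenation; hydride abstraction from benzylic C4' (cation stabilised by the para C7' methoxy group and the ring oxygen) and proton loss should give chromene 16, as known for 2,2-dimethylchromans, and the same reagent is known to turn isoflavanones into isoflavones across C2–C3. Both phenols are masked, so no quinone can form, and the C3 stereocentre disappears.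

Step 9
Reactants: 17 3-[7-methoxy-8-(methoxymethoxy)-2,2-dimethyl-2H-chromen-5-yl]-4-oxo-4H-chromen-7-yl acetate
Product: 18 7-hydroxy-3-(8-hydroxy-7-methoxy-2,2-dimethyl-2H-chromen-5-yl)-4H-chromen-4-one
Conditions: HCl (1.25 M in MeOH), THF, 40 °C
Reagents that add atoms: none
Why: Acid-catalysed acetal exchange should remove the MOM ether and acid-catalysed transesterification the aryl acetate in one operation; hydroxide is avoided because it opens ring C at C2, and the low temperature limits protonation of the chromene.

## Compound list

1 | 3,4-dihydroxy-5-methoxybenzaldehyde (5-hydroxyvanillin) | COc1cc(C=O)cc(O)c1O | starting material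
2 | 3-hydroxy-5-methoxy-4-(methoxymethoxy)benzaldehyde | COCOc1c(O)cc(C=O)cc1OC | intermediate
3 | 3-chloro-3-methylbut-1-yne | CC(C)(Cl)C#C | starting material
4 | 3-methoxy-4-(methoxymethoxy)-5-[(2-methylbut-3-yn-2-yl)oxy]benzaldehyde | COCOc1c(OC)cc(C=O)cc1OC(C)(C)C#C | intermediate
5 | 3-hydroxy-5-methoxy-4-(methoxymethoxy)-2-(3-methylbuta-1,2-dien-1-yl)benzaldehyde | COCOc1c(OC)cc(C=O)c(C=C=C(C)C)c1O | intermediate (not isolated)
6 | 7-methoxy-8-(methoxymethoxy)-2,2-dimethyl-2H-chromene-5-carbaldehyde | COCOc1c(OC)cc(C=O)c2c1OC(C)(C)C=C2 | intermediate
7 | 7-methoxy-8-(methoxymethoxy)-2,2-dimethyl-3,4-dihydro-2H-chromene-5-carbaldehyde | COCOc1c(OC)cc(C=O)c2c1OC(C)(C)CC2 | intermediate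
8 | 4-methylbenzenesulfonohydrazide | Cc1ccc(S(=O)(=O)NN)cc1 | starting material
9 | N'-[(E)-[7-methoxy-8-(methoxymethoxy)-2,2-dimethyl-3,4-dihydro-2H-chromen-5-yl]methylidene]-4-methylbenzenesulfonohydrazide | COCOc1c(OC)cc(/C=N/NS(=O)(=O)c3ccc(C)cc3)c2c1OC(C)(C)CC2 | intermediate
10 | 6-hydroxybenzofuran-3(2H)-one | O=C1COc2cc(O)ccc21 | starting material
11 | 3-oxo-2,3-dihydro-1-benzofuran-6-yl acetate | CC(=O)Oc1ccc2c(c1)OCC2=O | intermediate
12 | sodium salt of 9 (deprotonated at the sulfonamide nitrogen) | COCOc1c(OC)cc(/C=N/[N-]S(=O)(=O)c3ccc(C)cc3)c2c1OC(C)(C)CC2.[Na+] | intermediate (not isolated)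
13 | 5-(diazomethyl)-7-methoxy-8-(methoxymethoxy)-2,2-dimethyl-3,4-dihydro-2H-chromene | COCOc1c(OC)cc(C=[N+]=[N-])c2c1OC(C)(C)CC2 | intermediate (not isolated)
14 | 6-acetoxy-3-{diazonio[7-methoxy-8-(methoxymethoxy)-2,2-dimethyl-3,4-dihydro-2H-chromen-5-yl]methyl}-2,3-dihydro-1-benzofuran-3-olate (scandium-bound, mixture of diastereomers) | CC(=O)Oc1ccc2c(c1)OCC2([O-])C([N+]#N)c1cc(OC)c(OCOC)c2OC(C)(C)CCc12 | intermediate (not isolated)
15 | racemic 3-[7-methoxy-8-(methoxymethoxy)-2,2-dimethyl-3,4-dihydro-2H-chromen-5-yl]-4-oxo-3,4-dihydro-2H-chromen-7-yl acetate | CC(=O)Oc1ccc2c(c1)OCC(C2=O)c1cc(OC)c(OCOC)c2OC(C)(C)CCc12 | intermediate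
16 | racemic 3-[7-methoxy-8-(methoxymethoxy)-2,2-dimethyl-2H-chromen-5-yl]-4-oxo-3,4-dihydro-2H-chromen-7-yl acetate | CC(=O)Oc1ccc2c(c1)OCC(C2=O)c1cc(OC)c(OCOC)c2OC(C)(C)C=Cc12 | intermediate (not isolated)
17 | 3-[7-methoxy-8-(methoxymethoxy)-2,2-dimethyl-2H-chromen-5-yl]-4-oxo-4H-chromen-7-yl acetate | CC(=O)Oc1ccc2c(c1)occ(-c1cc(OC)c(OCOC)c3OC(C)(C)C=Cc13)c2=O | intermediate
18 | 7-hydroxy-3-(8-hydroxy-7-methoxy-2,2-dimethyl-2H-chromen-5-yl)-4H-chromen-4-one | COc1cc(-c2coc3cc(O)ccc3c2=O)c2c(c1O)OC(C)(C)C=C2 | target

## Step count and least certain steps

Total step count: 9. Longest linear sequence: 8 (steps 1, 2, 3, 4, 5, 7, 8, 9); the second branch is steps 6, 7, 8, 9.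

**Step 7 (key step, proposed new method).** The most likely failure is competing migration of the ring A carbon instead of the O-bound methylene. Electron-rich aryl groups are good migrating groups in diazo homologations, and an α-oxygen can lower the aptitude of a CH2 group inductively. O-alkylation of the enol form and loss of the diazo compound by self-coupling before addition are further hazards.

The fallback uses known chemistry, sets out from 9 and comes back to the route at 18:
- 9 is heated with purchased 2,4-bis(benzyloxy)benzaldehyde and K2CO3 in 1,4-dioxane at 110 °C. The released diazo compound adds to the formyl group and a hydride shift, where no carbon migration is in question, should give the deoxybenzoin 1-[2,4-bis(benzyloxy)phenyl]-2-[7-methoxy-8-(methoxymethoxy)-2,2-dimethyl-3,4-dihydro-2H-chromen-5-yl]ethan-1-one F1.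
- Hydrogenolysis (H2, Pd/C, EtOAc) should give 1-(2,4-dihydroxyphenyl)-2-[7-methoxy-8-(methoxymethoxy)-2,2-dimethyl-3,4-dihydro-2H-chromen-5-yl]ethan-1-one F2.
- N,N-Dimethylformamide dimethyl acetal in THF at 60 °C supplies C2 and closes ring C to 7-hydroxy-3-[7-methoxy-8-(methoxymethoxy)-2,2-dimethyl-3,4-dihydro-2H-chromen-5-yl]-4H-chromen-4-one F3.
- DDQ (1.2 equiv, benzene, 80 °C) dehydrogenates ring D to 7-hydroxy-3-[7-methoxy-8-(methoxymethoxy)-2,2-dimethyl-2H-chromen-5-yl]-4H-chromen-4-one F4.
- Methanolic HCl as in step 9 then gives 18.

**Step 8.** The likely failure is incomplete dehydrogenation of ring C once ring D is unsaturated, or oxidative degradation of the electron-rich chromene on long heating with excess quinone. The fallback sets out from 15 and comes back at 17. DDQ (1.1 equiv, benzene, 80 °C) is used only for ring D and 16 is isolated. Ring C is then dehydrogenated through its enol with 2-iodoxybenzoic acid in DMSO–toluene at 70 °C. No new compound is made.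

**Step 9.** The likely failure is acid-promoted addition of methanol to the chromene double bond, or its oligomerisation, during the time the ester methanolysis needs. The fallback sets out from 17 and comes back at 18 by two orthogonal unmaskings. Pyridinium 4-toluenesulfonate in tert-butanol at 80 °C removes only the MOM ether in a weakly acidic, poorly nucleophilic medium and should give 3-(8-hydroxy-7-methoxy-2,2-dimethyl-2H-chromen-5-yl)-4-oxo-4H-chromen-7-yl acetate F5. Brief treatment with K2CO3 in MeOH at 0 °C then cleaves the activated aryl acetate to 18.

**Step 4.** The likely failure is partial reduction of the formyl group, or stalling of the hindered alkene on the moderated catalyst. The fallback sets out from 6 and comes back at 7. The metal surface is given up for concerted hydrogen transfer from diimide, generated from dipotassium azodicarboxylate (KO2CN=NCO2K) and AcOH in MeOH–pyridine at rt, which does not reduce aldehydes or cleave benzylic C–O bonds at a useful rate. No new compound is made.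

## Further compounds

F1 | step 7 | 1-[2,4-bis(benzyloxy)phenyl]-2-[7-methoxy-8-(methoxymethoxy)-2,2-dimethyl-3,4-dihydro-2H-chromen-5-yl]ethan-1-one | COCOc1c(OC)cc(CC(=O)c3ccc(OCc4ccccc4)cc3OCc3ccccc3)c2c1OC(C)(C)CC2
F2 | step 7 | 1-(2,4-dihydroxyphenyl)-2-[7-methoxy-8-(methoxymethoxy)-2,2-dimethyl-3,4-dihydro-2H-chromen-5-yl]ethan-1-one | COCOc1c(OC)cc(CC(=O)c3ccc(O)cc3O)c2c1OC(C)(C)CC2
F3 | step 7 | 7-hydroxy-3-[7-methoxy-8-(methoxymethoxy)-2,2-dimethyl-3,4-dihydro-2H-chromen-5-yl]-4H-chromen-4-one | COCOc1c(OC)cc(-c3coc4cc(O)ccc4c3=O)c2c1OC(C)(C)CC2
F4 | step 7 | 7-hydroxy-3-[7-methoxy-8-(methoxymethoxy)-2,2-dimethyl-2H-chromen-5-yl]-4H-chromen-4-one | COCOc1c(OC)cc(-c3coc4cc(O)ccc4c3=O)c2c1OC(C)(C)C=C2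
F0 | step 8 | none | none
F5 | step 9 | 3-(8-hydroxy-7-methoxy-2,2-dimethyl-2H-chromen-5-yl)-4-oxo-4H-chromen-7-yl acetate | CC(=O)Oc1ccc2c(c1)occ(-c1cc(OC)c(O)c3OC(C)(C)C=Cc13)c2=O
F0 | step 4 | none | none
A1 | alternative 1 | 3-[7-methoxy-8-(methoxymethoxy)-2,2-dimethyl-2H-chromen-5-yl]-7-(methoxymethoxy)-4H-chromen-4-one | COc1cc(-c2coc3cc(OCOC)ccc3c2=O)c2c(c1OCOC)OC(C)(C)C=C2
A2 | alternative 1 | 3-[2-ethenyl-5-methoxy-4-(methoxymethoxy)-3-[(2-methylbut-3-en-2-yl)oxy]phenyl]-7-(methoxymethoxy)-4H-chromen-4-one | COc1cc(-c2coc3cc(OCOC)ccc3c2=O)c(C=C)c(OC(C)(C)C=C)c1OCOC
A3 | alternative 2 | methyl 2-[4-(benzyloxy)-3,5-dimethoxy-2-(3-methylbut-2-enoyl)phenyl]acetate | COC(=O)Cc1cc(OC)c(OCc2ccccc2)c(OC)c1C(=O)C=C(C)C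
A4 | alternative 2 | 4-(benzyloxy)-3,5-dimethoxy-2-(trimethylsilyl)phenyl trifluoromethanesulfonate | COc1cc(OS(=O)(=O)C(F)(F)F)c([Si](C)(C)C)c(OC)c1OCc1ccccc1
A5 | alternative 2 | methyl 5-methyl-3-oxohex-4-enoate | COC(=O)CC(=O)C=C(C)C
A6 | alternative 3 | 7-(benzyloxy)-3-[3-hydroxy-4,5-dimethoxy-2-(3-methylbut-2-en-1-yl)phenyl]-4H-chromen-4-one | COc1cc(-c2coc3cc(OCc4ccccc4)ccc3c2=O)c(CC=C(C)C)c(O)c1OC
A7 | alternative 3 | racemic 4-[(1Z)-1-[7-(benzyloxy)-4-oxo-4H-chromen-3-yl]-5-methylhexa-1,4-dien-1-yl]-2,3-dimethoxycyclobut-2-en-1-one | COC1=C(OC)C(/C(=C/CC=C(C)C)c2coc3cc(OCc4ccccc4)ccc3c2=O)C1=O
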